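**Retrosynthetic overview**
1. Target 42 comes from desilylation of 41. Its only ring (28-membered) is closed in step 22 by a chiral-phosphoric-acid-catalysed macrocyclising Passerini reaction of isocyano acid 38 with butanal 39 (C2–C3 bond, O1–C28 ester, C2 stereocentre).
2. 38 comes from seco formamide ester 35, made by Suzuki–Miyaura coupling (C13–C14) of alkenylboronate 15 with Z-vinyl iodide 34.
3. 15 comes from Fukuyama ketone coupling (C20–C21) of bromo ester 7 and thioester 11; C25 and C16 are set by Cu-catalysed SN2′ alkylations, C27 by Ir-catalysed hydrogenation.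
4. 34 comes from propargyl alcohol by carbomagnesiation/iodination (C12=C13), phosphoric-acid-catalysed anti-silyloxyallylboration (C8, C9) and a Cu-catalysed Henry reaction (C6, N).
5. Ring order: the chain stays open through step 21; the macrocycle is formed once (step 22) and then deprotected.

Locants C2–C28 are the ring numbering of 42 (O1, C2 carries propyl, C3 amide carbonyl, N4, C28 ester carbonyl). TBS = tert-butyldimethylsilyl, Bpin = 4,4,5,5-tetramethyl-1,3,2-dioxaborolan-2-yl, (R)-TRIP = (R)-3,3′-bis(2,4,6-triisopropylphenyl)-1,1′-binaphthyl-2,2′-diyl hydrogen phosphate.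

Assumption: each chiral catalyst is taken as the enantiomer expected to give the drawn centre; if its sense proves opposite, the mirror-image catalyst is used with no other change.

**West fragment (steps 1–9)**

Step 1
Reactants: 1 6-bromohex-1-ene; 2 (E)-1,4-dibromobut-2-ene
Product: 3 (E)-1,7-dibromohept-2-ene
Conditions: second-generation Grubbs catalyst (2 mol %), 2 (3 equiv), CH2Cl2, 40 °C
Reagents that add atoms: none
Why: olefin cross-metathesis of a terminal alkene with an excess of the symmetrical allylic dibromide gives the thermodynamically favoured E allylic bromide and leaves the primary alkyl bromide untouched (no stereocentre).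

Step 2
Reactants: 3 (E)-1,7-dibromohept-2-ene
Product: 4 (3R)-7-bromo-3-methylhept-1-ene
Conditions: MeMgBr (1.2 equiv), CuBr·SMe2 (1 mol %), (R,R)-Taniaphos (1.1 mol %), CH2Cl2, −78 °C
Reagents that add atoms: methylmagnesium bromide, C[Mg]Br
Why: copper-catalysed asymmetric allylic alkylation (SN2′) in which the chiral ferrocenyl diphosphine–copper complex delivers methyl to one face of the γ-carbon, setting the first stereocentre (future C25, R) with branched selectivity while the alkyl bromide is inert at −78 °C.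

Step 3
Reactants: 4 (3R)-7-bromo-3-methylhept-1-ene; 5 methyl methacrylate
Product: 6 methyl (2E,4R)-8-bromo-2,4-dimethyloct-2-enoate
Conditions: second-generation Hoveyda–Grubbs catalyst (5 mol %), 5 (10 equiv), CH2Cl2, 45 °C
Reagents that add atoms: none
Why: cross-metathesis between the α-branched terminal alkene and the non-dimerising 1,1-disubstituted acrylate gives the E trisubstituted enoate under thermodynamic control without touching the allylic stereocentre.

Step 4
Reactants: 6 methyl (2E,4R)-8-bromo-2,4-dimethyloct-2-enoate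
Product: 7 methyl (2S,4R)-8-bromo-2,4-dimethyloctanoate
Conditions: H2 (50 bar), [Ir(cod)(L)]BArF (1 mol %, L = chiral bicyclic pyridyl di-tert-butylphosphinite), CH2Cl2, rt
Reagents that add atoms: none
Why: iridium-catalysed asymmetric hydrogenation of a trisubstituted α-methyl enoate in which the N,P ligand rather than the γ-methyl group selects the alkene face, giving the (2S) centre (future C27) and hence the 2,4-anti dimethyl array.

Step 5
Reactants: 8 methyl hex-5-enoate; 2 (E)-1,4-dibromobut-2-ene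
Product: 9 methyl (5E)-7-bromohept-5-enoate
Conditions: second-generation Grubbs catalyst (2 mol %), 2 (3 equiv), CH2Cl2, 40 °C
Reagents that add atoms: none
Why: olefin cross-metathesis as in step 1 gives the E allylic bromide and the ester is inert (no stereocentre).

Step 6
Reactants: 9 methyl (5E)-7-bromohept-5-enoate
Product: 10 methyl (5R)-5-ethylhept-6-enoate
Conditions: EtMgBr (1.2 equiv), CuBr·SMe2 (1 mol %), (R,R)-Taniaphos (1.1 mol %), CH2Cl2, −78 °C
Reagents that add atoms: ethylmagnesium bromide, CC[Mg]Br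
Why: copper-catalysed asymmetric SN2′ allylic alkylation places ethyl on the γ-carbon under ligand control to set the (5R) centre (future C16), and the ester does not react with the Grignard reagent at −78 °C.

Step 7
Reactants: 10 methyl (5R)-5-ethylhept-6-enoate
Product: 11 S-ethyl (5R)-5-ethylhept-6-enethioate
Conditions: AlMe3, EtSH, CH2Cl2, 0 °C → rt
Reagents that add atoms: ethanethiol, CCS
Why: ester-to-thioester exchange with the aluminium thiolate formed from AlMe3 and the thiol (transacylation) activates the acyl group for ketone synthesis without touching the stereocentre or the alkene.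

Step 8
Reactants: 7 methyl (2S,4R)-8-bromo-2,4-dimethyloctanoate; 11 S-ethyl (5R)-5-ethylhept-6-enethioate
Product: 13 methyl (2S,4R,13R)-13-ethyl-2,4-dimethyl-9-oxopentadec-14-enoate, via alkylzinc bromide 12 (not isolated)
Conditions: Zn, LiCl, THF, 50 °C; then 11, PdCl2(PPh3)2 (5 mol %), toluene, rt
Reagents that add atoms: none
Why: Fukuyama coupling in which LiCl-assisted zinc insertion into the primary bromide tolerates the methyl ester and zerovalent palladium then couples the alkylzinc with the thioester to form the C20 ketone (C20–C21 bond) without over-addition.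

Step 9
Reactants: 13 methyl (2S,4R,13R)-13-ethyl-2,4-dimethyl-9-oxopentadec-14-enoate; 14 4,4,5,5-tetramethyl-2-vinyl-1,3,2-dioxaborolane
Product: 15 methyl (2S,4R,13R,14E)-13-ethyl-2,4-dimethyl-9-oxo-15-(Bpin)pentadec-14-enoate
Conditions: second-generation Hoveyda–Grubbs catalyst (5 mol %), 14 (3 equiv), CH2Cl2, 40 °C
Reagents that add atoms: none
Why: cross-metathesis of the terminal alkene with the vinylboronate gives the E alkenylboronate because the allylic branch disfavours the Z isomer, and ketone and ester are inert.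

**East fragment (steps 10–18)**

Step 10
Reactants: 16 prop-2-yn-1-ol; 17 [2-(1,3-dioxan-2-yl)ethyl]magnesium bromide
Product: 19 (2Z)-2-[2-(1,3-dioxan-2-yl)ethyl]-3-iodoprop-2-en-1-ol, via alkenylmagnesium alkoxide chelate 18 (not isolated)
Conditions: 17 (2.3 equiv), CuI (10 mol %), THF, 0 °C → rt; then I2, −78 → 0 °C
Reagents that add atoms: iodine, II
Why: copper-catalysed anti-carbomagnesiation of the propargylic magnesium alkoxide adds the alkyl group to the internal carbon and forms a five-membered alkenylmagnesium chelate whose iodinolysis with retention gives the Z iodoalkene that fixes the C12=C13 geometry (no stereocentre).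

Step 11
Reactants: 19 (2Z)-2-[2-(1,3-dioxan-2-yl)ethyl]-3-iodoprop-2-en-1-ol
Product: 20 2-[(3Z)-4-iodo-3-(methoxymethyl)but-3-en-1-yl]-1,3-dioxane
Conditions: NaH, MeI, THF, 0 °C → rt
Reagents that add atoms: iodomethane, CI
Why: Williamson ether synthesis of the allylic alkoxide with iodomethane installs the methoxymethyl group, and the vinyl iodide and acetal are stable to NaH.

Step 12
Reactants: 20 2-[(3Z)-4-iodo-3-(methoxymethyl)but-3-en-1-yl]-1,3-dioxane
Product: 21 (4Z)-5-iodo-4-(methoxymethyl)pent-4-enal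
Conditions: 1 M HCl, THF, 45 °C
Reagents that add atoms: water, O
Why: acid-catalysed acetal hydrolysis releases the aldehyde while the vinyl iodide and the primary allylic methyl ether are stable to dilute acid.

Step 13
Reactants: 21 (4Z)-5-iodo-4-(methoxymethyl)pent-4-enal; 22 tert-butyldimethyl{[(2E)-3-(Bpin)prop-2-en-1-yl]oxy}silane
Product: 25 (3S,4R,7Z)-3-[(tert-butyldimethylsilyl)oxy]-8-iodo-7-(methoxymethyl)octa-1,7-dien-4-ol, via γ-silyloxyallylboronate 23 (not isolated), via borate ester 24 (not isolated)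
Conditions: 22, [Ir(cod)(PPh2Me)2]PF6 (3 mol %, H2-activated), THF, rt; then 21, (S)-TRIP (5 mol %), 4 Å MS, toluene, −30 °C; aq. NaHCO3
Reagents that add atoms: none
Why: a cationic iridium hydride moves the double bond of 22 into conjugation with oxygen to give the E γ-silyloxyallylboronate, and the chiral phosphoric acid then catalyses its allylboration of 21 through a closed chair transition state in which the E geometry gives the anti relationship and the catalyst selects the aldehyde face, setting C9 (R) and C8 (S) in one metal-free asymmetric C–C bond formation (chiral Brønsted acid-catalysed alkoxyallylboration).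

Step 14
Reactants: 25 (3S,4R,7Z)-3-[(tert-butyldimethylsilyl)oxy]-8-iodo-7-(methoxymethyl)octa-1,7-dien-4-ol
Product: 26 (3S,4R,7Z)-3,4-bis[(tert-butyldimethylsilyl)oxy]-8-iodo-7-(methoxymethyl)octa-1,7-diene
Conditions: TBSOTf, 2,6-lutidine, CH2Cl2, −78 → 0 °C
Reagents that add atoms: tert-butyldimethylsilyl trifluoromethanesulfonate, CC(C)(C)[Si](C)(C)OS(=O)(=O)C(F)(F)F
Why: silylation of the secondary alcohol with the silyl triflate and a hindered base gives the bis-silyl ether, and any 1,2-silyl shift is without consequence because both oxygens end up carrying the same group.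

Step 15
Reactants: 26 (3S,4R,7Z)-3,4-bis[(tert-butyldimethylsilyl)oxy]-8-iodo-7-(methoxymethyl)octa-1,7-diene
Product: 29 (3S,4R,7Z)-3,4-bis[(tert-butyldimethylsilyl)oxy]-8-iodo-7-(methoxymethyl)oct-7-enal, via alkylborane 27 (not isolated), via primary alcohol 28 (not isolated)
Conditions: 9-BBN, THF, rt; then NMO (excess), Pr4N[RuO4] (5 mol %), 4 Å MS, CH2Cl2, rt
Reagents that add atoms: 4-methylmorpholine N-oxide, C[N+]1([O-])CCOCC1
Why: anti-Markovnikov hydroboration of the only monosubstituted alkene with 9-BBN, followed in the same flask by N-oxide oxidation of the C–B bond and perruthenate-catalysed (Ley–Griffith) oxidation of the primary alcohol, gives the aldehyde, and the hindered iodoalkene does not hydroborate.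

Step 16
Reactants: 29 (3S,4R,7Z)-3,4-bis[(tert-butyldimethylsilyl)oxy]-8-iodo-7-(methoxymethyl)oct-7-enal; 30 nitromethane
Product: 31 (2S,4S,5R,8Z)-4,5-bis[(tert-butyldimethylsilyl)oxy]-9-iodo-8-(methoxymethyl)-1-nitronon-8-en-2-ol
Conditions: 30 (10 equiv), Cu(OAc)2·H2O (10 mol %), (3aS,8aR)-inda-box bis(oxazoline) (11 mol %), EtOH, rt
Reagents that add atoms: none
Why: copper–bis(oxazoline)-catalysed asymmetric Henry (nitroaldol) reaction in which the chiral divalent copper acetate complex controls the face of the aldehyde to set C6 (S), the mild acetate base avoiding β-elimination of the silyloxy group.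

Step 17
Reactants: 31 (2S,4S,5R,8Z)-4,5-bis[(tert-butyldimethylsilyl)oxy]-9-iodo-8-(methoxymethyl)-1-nitronon-8-en-2-ol
Product: 32 (2S,4S,5R,8Z)-2,4,5-tris[(tert-butyldimethylsilyl)oxy]-9-iodo-8-(methoxymethyl)-1-nitronon-8-ene
Conditions: TBSOTf, 2,6-lutidine, CH2Cl2, −78 → 0 °C
Reagents that add atoms: tert-butyldimethylsilyl trifluoromethanesulfonate, CC(C)(C)[Si](C)(C)OS(=O)(=O)C(F)(F)F
Why: silylation of the nitro alcohol blocks retro-Henry cleavage and gives the uniformly protected triol.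

Step 18
Reactants: 32 (2S,4S,5R,8Z)-2,4,5-tris[(tert-butyldimethylsilyl)oxy]-9-iodo-8-(methoxymethyl)-1-nitronon-8-ene
Product: 34 N-[(2S,4S,5R,8Z)-2,4,5-tris[(tert-butyldimethylsilyl)oxy]-9-iodo-8-(methoxymethyl)non-8-en-1-yl]formamide, via primary amine 33 (not isolated)
Conditions: Zn, AcOH, THF, rt; filtration and NaHCO3 wash; then HCO2Et, 55 °C
Reagents that add atoms: ethyl formate, CCOC=O
Why: zinc in acetic acid reduces the primary nitro group to the amine without touching the vinyl iodide or silyl ethers, and aminolysis of ethyl formate then gives the formamide (nitro reduction followed by N-formylation).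

**Union and ring closure (steps 19–23)**

Step 19
Reactants: 15 methyl (2S,4R,13R,14E)-13-ethyl-2,4-dimethyl-9-oxo-15-(Bpin)pentadec-14-enoate; 34 N-[(2S,4S,5R,8Z)-2,4,5-tris[(tert-butyldimethylsilyl)oxy]-9-iodo-8-(methoxymethyl)non-8-en-1-yl]formamide
Product: 35 methyl (2S,4R,13R,14E,16Z,20R,21S,23S)-20,21,23-tris[(tert-butyldimethylsilyl)oxy]-13-ethyl-24-formamido-17-(methoxymethyl)-2,4-dimethyl-9-oxotetracosa-14,16-dienoate
Conditions: PdCl2(dppf) (5 mol %), K3PO4, THF/H2O, 40 °C
Reagents that add atoms: none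
Why: Suzuki–Miyaura coupling of the E alkenylboronate with the Z vinyl iodide proceeds with retention at both partners to form the C13–C14 bond and the (12Z,14E) diene, and formamide, ketone, ester and silyl ethers tolerate aqueous phosphate.

Step 20
Reactants: 35 methyl (2S,4R,13R,14E,16Z,20R,21S,23S)-20,21,23-tris[(tert-butyldimethylsilyl)oxy]-13-ethyl-24-formamido-17-(methoxymethyl)-2,4-dimethyl-9-oxotetracosa-14,16-dienoate
Product: 36 methyl (2S,4R,13R,14E,16Z,20R,21S,23S)-20,21,23-tris[(tert-butyldimethylsilyl)oxy]-13-ethyl-24-isocyano-17-(methoxymethyl)-2,4-dimethyl-9-oxotetracosa-14,16-dienoate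
Conditions: POCl3, Et3N, CH2Cl2, −30 → 0 °C
Reagents that add atoms: none
Why: dehydration of the secondary formamide with POCl3 and Et3N (Ugi isocyanide synthesis) gives the isocyanide after the last palladium step, and ketone, ester and silyl ethers are unaffected at low temperature.

Step 21
Reactants: 36 methyl (2S,4R,13R,14E,16Z,20R,21S,23S)-20,21,23-tris[(tert-butyldimethylsilyl)oxy]-13-ethyl-24-isocyano-17-(methoxymethyl)-2,4-dimethyl-9-oxotetracosa-14,16-dienoate
Product: 38 (2S,4R,13R,14E,16Z,20R,21S,23S)-20,21,23-tris[(tert-butyldimethylsilyl)oxy]-13-ethyl-24-isocyano-17-(methoxymethyl)-2,4-dimethyl-9-oxotetracosa-14,16-dienoic acid, via lithium carboxylate 37 (not isolated)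
Conditions: LiOH, THF/MeOH/H2O, rt; then H3PO4 to pH 5, 0 °C
Reagents that add atoms: lithium hydroxide, [Li+].[OH-]
Why: saponification of the methyl ester is compatible with the base-stable isocyanide and silyl ethers, and buffered acidification at 0 °C liberates the isocyano acid for immediate use without epimerising C27.

Step 22
Reactants: 38 (2S,4R,13R,14E,16Z,20R,21S,23S)-20,21,23-tris[(tert-butyldimethylsilyl)oxy]-13-ethyl-24-isocyano-17-(methoxymethyl)-2,4-dimethyl-9-oxotetracosa-14,16-dienoic acid; 39 butanal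
Product: 41 (2S,6S,8S,9R,12Z,14E,16R,25R,27S)-6,8,9-tris[(tert-butyldimethylsilyl)oxy]-16-ethyl-12-(methoxymethyl)-25,27-dimethyl-2-propyl-1-oxa-4-azacyclooctacosa-12,14-diene-3,20,28-trione, via macrocyclic imidate 40 (not isolated)
Conditions: (R)-TRIP (20 mol %), 39 (10 equiv), 4 Å MS, CH2Cl2, rt; 38 added over 12 h (final 2 mM)
Reagents that add atoms: none
Why: Proposed new method: the chiral BINOL phosphoric acid is expected to bind the carboxylic acid of 38 as a hydrogen-bonded heterodimer that activates butanal, so that the tethered isocyanide adds to one face of the aldehyde while the carboxylate traps the nitrilium carbon to give macrocyclic imidate 40, whose Mumm 1,4-acyl shift delivers the 28-membered α-acyloxy amide with C2 (S) set by the catalyst and the C2–C3 and O1–C28 bonds formed together; slow addition keeps 38 dilute against excess aldehyde so that ring closure, first order in 38, outruns oligomerisation; the closest known reactions are the chiral phosphoric acid-catalysed enantioselective three-component Passerini reaction and uncatalysed Passerini macrocyclisations of isocyano acids, which have not been combined or applied to a stereochemically complex seco acid.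

Step 23
Reactants: 41 (2S,6S,8S,9R,12Z,14E,16R,25R,27S)-6,8,9-tris[(tert-butyldimethylsilyl)oxy]-16-ethyl-12-(methoxymethyl)-25,27-dimethyl-2-propyl-1-oxa-4-azacyclooctacosa-12,14-diene-3,20,28-trione
Product: 42 (2S,6S,8S,9R,12Z,14E,16R,25R,27S)-16-ethyl-6,8,9-trihydroxy-12-(methoxymethyl)-25,27-dimethyl-2-propyl-1-oxa-4-azacyclooctacosa-12,14-diene-3,20,28-trione
Conditions: HF·pyridine, pyridine, THF, 0 °C → rt
Reagents that add atoms: none
Why: fluoride-mediated cleavage of the three silyl ethers with buffered HF·pyridine leaves the lactone, lactam, ketone, allylic methyl ether and diene intact and gives the target.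

**Compound list**

1 | 6-bromohex-1-ene | C=CCCCCBr | starting material
2 | (E)-1,4-dibromobut-2-ene | BrC/C=C/CBr | starting material
3 | (E)-1,7-dibromohept-2-ene | BrC/C=C/CCCCBr | intermediate
4 | (3R)-7-bromo-3-methylhept-1-ene | C=C[C@H](C)CCCCBr | intermediate
5 | methyl methacrylate | C=C(C)C(=O)OC | starting material
6 | methyl (2E,4R)-8-bromo-2,4-dimethyloct-2-enoate | COC(=O)/C(C)=C/[C@H](C)CCCCBr | intermediate
7 | methyl (2S,4R)-8-bromo-2,4-dimethyloctanoate | COC(=O)[C@@H](C)C[C@H](C)CCCCBr | intermediate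
8 | methyl hex-5-enoate | C=CCCCC(=O)OC | starting material
9 | methyl (5E)-7-bromohept-5-enoate | COC(=O)CCC/C=C/CBr | intermediate
10 | methyl (5R)-5-ethylhept-6-enoate | COC(=O)CCC[C@@H](CC)C=C | intermediate
11 | S-ethyl (5R)-5-ethylhept-6-enethioate | CCSC(=O)CCC[C@@H](CC)C=C | intermediate
12 | [(5R,7S)-8-methoxy-5,7-dimethyl-8-oxooctyl]zinc bromide | COC(=O)[C@@H](C)C[C@H](C)CCCC[Zn]Br | intermediate
13 | methyl (2S,4R,13R)-13-ethyl-2,4-dimethyl-9-oxopentadec-14-enoate | COC(=O)[C@@H](C)C[C@H](C)CCCCC(=O)CCC[C@@H](CC)C=C | intermediate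
14 | 4,4,5,5-tetramethyl-2-vinyl-1,3,2-dioxaborolane | C=CB1OC(C)(C)C(C)(C)O1 | starting material
15 | methyl (2S,4R,13R,14E)-13-ethyl-2,4-dimethyl-9-oxo-15-(Bpin)pentadec-14-enoate | COC(=O)[C@@H](C)C[C@H](C)CCCCC(=O)CCC[C@@H](CC)/C=C/B1OC(C)(C)C(C)(C)O1 | intermediate
16 | prop-2-yn-1-ol | C#CCO | starting material
17 | [2-(1,3-dioxan-2-yl)ethyl]magnesium bromide | Br[Mg]CCC1OCCCO1 | starting material
18 | 4-[2-(1,3-dioxan-2-yl)ethyl]-2,5-dihydro-1,2-oxamagnesole (alkenylmagnesium alkoxide chelate) | O1CC(CCC2OCCCO2)=C[Mg]1 | intermediate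
19 | (2Z)-2-[2-(1,3-dioxan-2-yl)ethyl]-3-iodoprop-2-en-1-ol | I/C=C(\CO)CCC1OCCCO1 | intermediate
20 | 2-[(3Z)-4-iodo-3-(methoxymethyl)but-3-en-1-yl]-1,3-dioxane | I/C=C(\COC)CCC1OCCCO1 | intermediate
21 | (4Z)-5-iodo-4-(methoxymethyl)pent-4-enal | I/C=C(\COC)CCC=O | intermediate
22 | tert-butyldimethyl{[(2E)-3-(Bpin)prop-2-en-1-yl]oxy}silane | CC(C)(C)[Si](C)(C)OC/C=C/B1OC(C)(C)C(C)(C)O1 | starting material
23 | tert-butyldimethyl{[(1E)-3-(Bpin)prop-1-en-1-yl]oxy}silane | CC(C)(C)[Si](C)(C)O/C=C/CB1OC(C)(C)C(C)(C)O1 | intermediate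
24 | 2-{[(3S,4R,7Z)-3-(TBSO)-8-iodo-7-(methoxymethyl)octa-1,7-dien-4-yl]oxy}-4,4,5,5-tetramethyl-1,3,2-dioxaborolane | I/C=C(\COC)CC[C@@H](OB1OC(C)(C)C(C)(C)O1)[C@@H](O[Si](C)(C)C(C)(C)C)C=C | intermediate
25 | (3S,4R,7Z)-3-[(tert-butyldimethylsilyl)oxy]-8-iodo-7-(methoxymethyl)octa-1,7-dien-4-ol | I/C=C(\COC)CC[C@@H](O)[C@@H](O[Si](C)(C)C(C)(C)C)C=C | intermediate
26 | (3S,4R,7Z)-3,4-bis[(tert-butyldimethylsilyl)oxy]-8-iodo-7-(methoxymethyl)octa-1,7-diene | I/C=C(\COC)CC[C@@H](O[Si](C)(C)C(C)(C)C)[C@@H](O[Si](C)(C)C(C)(C)C)C=C | intermediate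
27 | 9-[(3S,4R,7Z)-3,4-bis(TBSO)-8-iodo-7-(methoxymethyl)oct-7-en-1-yl]-9-borabicyclo[3.3.1]nonane | I/C=C(\COC)CC[C@@H](O[Si](C)(C)C(C)(C)C)[C@@H](O[Si](C)(C)C(C)(C)C)CCB1C2CCCC1CCC2 | intermediate
28 | (3S,4R,7Z)-3,4-bis(TBSO)-8-iodo-7-(methoxymethyl)oct-7-en-1-ol | I/C=C(\COC)CC[C@@H](O[Si](C)(C)C(C)(C)C)[C@@H](O[Si](C)(C)C(C)(C)C)CCO | intermediate
29 | (3S,4R,7Z)-3,4-bis[(tert-butyldimethylsilyl)oxy]-8-iodo-7-(methoxymethyl)oct-7-enal | I/C=C(\COC)CC[C@@H](O[Si](C)(C)C(C)(C)C)[C@@H](O[Si](C)(C)C(C)(C)C)CC=O | intermediate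
30 | nitromethane | C[N+](=O)[O-] | starting material
31 | (2S,4S,5R,8Z)-4,5-bis[(tert-butyldimethylsilyl)oxy]-9-iodo-8-(methoxymethyl)-1-nitronon-8-en-2-ol | I/C=C(\COC)CC[C@@H](O[Si](C)(C)C(C)(C)C)[C@@H](O[Si](C)(C)C(C)(C)C)C[C@H](O)C[N+](=O)[O-] | intermediate
32 | (2S,4S,5R,8Z)-2,4,5-tris[(tert-butyldimethylsilyl)oxy]-9-iodo-8-(methoxymethyl)-1-nitronon-8-ene | I/C=C(\COC)CC[C@@H](O[Si](C)(C)C(C)(C)C)[C@@H](O[Si](C)(C)C(C)(C)C)C[C@H](O[Si](C)(C)C(C)(C)C)C[N+](=O)[O-] | intermediate
33 | (2S,4S,5R,8Z)-2,4,5-tris(TBSO)-9-iodo-8-(methoxymethyl)non-8-en-1-amine | I/C=C(\COC)CC[C@@H](O[Si](C)(C)C(C)(C)C)[C@@H](O[Si](C)(C)C(C)(C)C)C[C@H](O[Si](C)(C)C(C)(C)C)CN | intermediate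
34 | N-[(2S,4S,5R,8Z)-2,4,5-tris[(tert-butyldimethylsilyl)oxy]-9-iodo-8-(methoxymethyl)non-8-en-1-yl]formamide | I/C=C(\COC)CC[C@@H](O[Si](C)(C)C(C)(C)C)[C@@H](O[Si](C)(C)C(C)(C)C)C[C@H](O[Si](C)(C)C(C)(C)C)CNC=O | intermediate
35 | methyl (2S,4R,13R,14E,16Z,20R,21S,23S)-20,21,23-tris(TBSO)-13-ethyl-24-formamido-17-(methoxymethyl)-2,4-dimethyl-9-oxotetracosa-14,16-dienoate | COC(=O)[C@@H](C)C[C@H](C)CCCCC(=O)CCC[C@@H](CC)/C=C/C=C(\COC)CC[C@@H](O[Si](C)(C)C(C)(C)C)[C@@H](O[Si](C)(C)C(C)(C)C)C[C@H](O[Si](C)(C)C(C)(C)C)CNC=O | intermediate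
36 | methyl (2S,4R,13R,14E,16Z,20R,21S,23S)-20,21,23-tris(TBSO)-13-ethyl-24-isocyano-17-(methoxymethyl)-2,4-dimethyl-9-oxotetracosa-14,16-dienoate | COC(=O)[C@@H](C)C[C@H](C)CCCCC(=O)CCC[C@@H](CC)/C=C/C=C(\COC)CC[C@@H](O[Si](C)(C)C(C)(C)C)[C@@H](O[Si](C)(C)C(C)(C)C)C[C@H](O[Si](C)(C)C(C)(C)C)C[N+]#[C-] | intermediate
37 | lithium (2S,4R,13R,14E,16Z,20R,21S,23S)-20,21,23-tris(TBSO)-13-ethyl-24-isocyano-17-(methoxymethyl)-2,4-dimethyl-9-oxotetracosa-14,16-dienoate | [Li+].[O-]C(=O)[C@@H](C)C[C@H](C)CCCCC(=O)CCC[C@@H](CC)/C=C/C=C(\COC)CC[C@@H](O[Si](C)(C)C(C)(C)C)[C@@H](O[Si](C)(C)C(C)(C)C)C[C@H](O[Si](C)(C)C(C)(C)C)C[N+]#[C-] | intermediate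
38 | (2S,4R,13R,14E,16Z,20R,21S,23S)-20,21,23-tris(TBSO)-13-ethyl-24-isocyano-17-(methoxymethyl)-2,4-dimethyl-9-oxotetracosa-14,16-dienoic acid | OC(=O)[C@@H](C)C[C@H](C)CCCCC(=O)CCC[C@@H](CC)/C=C/C=C(\COC)CC[C@@H](O[Si](C)(C)C(C)(C)C)[C@@H](O[Si](C)(C)C(C)(C)C)C[C@H](O[Si](C)(C)C(C)(C)C)C[N+]#[C-] | intermediate
39 | butanal | CCCC=O | starting material
40 | 27-membered cyclic O-acyl imidate (carboxylate oxygen of 38 bonded to the former isocyanide carbon, which carries C=N and a (1S)-1-hydroxybutyl group) | O1C(=O)[C@@H](C)C[C@H](C)CCCCC(=O)CCC[C@@H](CC)/C=C/C=C(\COC)CC[C@@H](O[Si](C)(C)C(C)(C)C)[C@@H](O[Si](C)(C)C(C)(C)C)C[C@H](O[Si](C)(C)C(C)(C)C)CN=C1[C@@H](O)CCC | intermediate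
41 | (2S,6S,8S,9R,12Z,14E,16R,25R,27S)-6,8,9-tris(TBSO)-16-ethyl-12-(methoxymethyl)-25,27-dimethyl-2-propyl-1-oxa-4-azacyclooctacosa-12,14-diene-3,20,28-trione | CCC[C@@H]1OC(=O)[C@@H](C)C[C@H](C)CCCCC(=O)CCC[C@@H](CC)/C=C/C=C(\COC)CC[C@@H](O[Si](C)(C)C(C)(C)C)[C@@H](O[Si](C)(C)C(C)(C)C)C[C@H](O[Si](C)(C)C(C)(C)C)CNC1=O | intermediate
42 | (2S,6S,8S,9R,12Z,14E,16R,25R,27S)-16-ethyl-6,8,9-trihydroxy-12-(methoxymethyl)-25,27-dimethyl-2-propyl-1-oxa-4-azacyclooctacosa-12,14-diene-3,20,28-trione | CCC[C@@H]1OC(=O)[C@@H](C)C[C@H](C)CCCCC(=O)CCC[C@@H](CC)/C=C/C=C(\COC)CC[C@@H](O)[C@@H](O)C[C@H](O)CNC1=O | target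

**Step count and risk**

Total: 23 steps. Longest linear sequence: 14 steps (16 → 42, steps 10–23); the West fragment joins after 9 steps (longest line 1 → 15 is 6 steps).

Three steps most likely to fail:

Step 22 (proposed new step). Risks are oligomerisation, a slow termolecular event at high dilution, and mismatch between the catalyst and the C27 and C6 centres. The fallback uses known chemistry and closes the ring at the diene instead. It sets out from 34 and 15. Formamide 34 is dehydrated (POCl3, Et3N) to the iodo isocyanide F1. Ester 15 is saponified (LiOH, THF/H2O) to the boronate acid F2. F1, F2 and butanal 39 are joined by the known intermolecular chiral-phosphoric-acid-catalysed three-component Passerini reaction to the acyclic α-acyloxy amide F3. Intramolecular Suzuki–Miyaura coupling of F3 (Pd(PPh3)4, K3PO4, THF/H2O, 1 mM) forms the C13–C14 bond and comes back to the route at 41.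

Step 3. Cross-metathesis of an α-branched alkene with a 1,1-disubstituted acrylate can be sluggish. The fallback sets out from 4: ozonolysis (O3, CH2Cl2, −78 °C; PPh3) gives (2R)-6-bromo-2-methylhexanal F4, and Wittig olefination with methyl 2-(triphenylphosphoranylidene)propanoate (toluene, 80 °C) comes back to the route at 6.

Step 13. The tandem isomerisation/allylboration depends on clean E-selective isomerisation and on the silyloxy reagent behaving like known alkoxy reagents under acid catalysis. The fallback sets out from 21: iridium-catalysed transfer-hydrogenative anti-alkoxyallylation with prop-2-ene-1,1-diyl dibenzoate ([Ir(cod)Cl]2, (S)-SEGPHOS, 4-cyano-3-nitrobenzoic acid, Cs2CO3, i-PrOH, THF, 90 °C) gives the anti hydroxy benzoate F5. Methanolysis (K2CO3, MeOH) gives the anti diol F6, and double silylation (TBSOTf, 2,6-lutidine) comes back to the route at 26.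

**Further compounds**

F1 | step 22 | (2S,4S,5R,8Z)-2,4,5-tris[(tert-butyldimethylsilyl)oxy]-9-iodo-1-isocyano-8-(methoxymethyl)non-8-ene | I/C=C(\COC)CC[C@@H](O[Si](C)(C)C(C)(C)C)[C@@H](O[Si](C)(C)C(C)(C)C)C[C@H](O[Si](C)(C)C(C)(C)C)C[N+]#[C-]
F2 | step 22 | (2S,4R,13R,14E)-13-ethyl-2,4-dimethyl-9-oxo-15-(Bpin)pentadec-14-enoic acid | OC(=O)[C@@H](C)C[C@H](C)CCCCC(=O)CCC[C@@H](CC)/C=C/B1OC(C)(C)C(C)(C)O1
F3 | step 22 | (2S)-1-{[(2S,4S,5R,8Z)-2,4,5-tris(TBSO)-9-iodo-8-(methoxymethyl)non-8-en-1-yl]amino}-1-oxopentan-2-yl (2S,4R,13R,14E)-13-ethyl-2,4-dimethyl-9-oxo-15-(Bpin)pentadec-14-enoate | CCC[C@H](OC(=O)[C@@H](C)C[C@H](C)CCCCC(=O)CCC[C@@H](CC)/C=C/B1OC(C)(C)C(C)(C)O1)C(=O)NC[C@@H](O[Si](C)(C)C(C)(C)C)C[C@H](O[Si](C)(C)C(C)(C)C)[C@H](O[Si](C)(C)C(C)(C)C)CC/C(COC)=C/I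
F4 | step 3 | (2R)-6-bromo-2-methylhexanal | O=C[C@H](C)CCCCBr
F5 | step 13 | (3S,4R,7Z)-4-hydroxy-8-iodo-7-(methoxymethyl)octa-1,7-dien-3-yl benzoate | I/C=C(\COC)CC[C@@H](O)[C@@H](OC(=O)c1ccccc1)C=C
F6 | step 13 | (3S,4R,7Z)-8-iodo-7-(methoxymethyl)octa-1,7-diene-3,4-diol | I/C=C(\COC)CC[C@@H](O)[C@@H](O)C=C
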